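A direct plan would make the C3–C4 bond of the acyl chain by an alkyl–alkyl Negishi coupling in one flask.
Zinc dust would insert into the C–Br bond of benzyl 3-bromopropanoate A1 to give (3-benzyloxy-3-oxopropyl)zinc bromide A2, a zinc homoenolate.
A2 would then be coupled with 1-bromoicosane A3 over Pd2(dba)3 (zerovalent palladium) and tricyclopentylphosphine to give the target ester.
Weakest operation, the zinc insertion into A1 β to the ester: elimination or reduction of the bromide of A1 would compete, and A2 could not be purified or reliably titrated, so an excess would be spent.
Second weakest, the C(sp3)–C(sp3) coupling of the unactivated primary bromide A3: β-hydride elimination and protodemetalation would give waxy C20 by-products next to a waxy product. This is the operation one would least like to run on all of A3.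
The plan has no ring or stereocentre to leave to chance and wastes no steps, but it stakes palladium, an air-sensitive phosphine and a preformed C20 halide on one CH2–CH2 bond.

**Plan of the new route**
The retrosynthesis cuts C4–C5 of the acyl chain and takes both carbons at the same polarity, as primary alkyl radicals set free at an anode from two carboxylic acids.
C1–C4, with the benzyl ester in place, come from glutaric anhydride 1 and benzyl alcohol 2 through the half ester 3; C5–C23 come from icosanoic acid 4.
Mixed Kolbe electrolysis of 3 and 4 gives the radicals 5 and 6, whose recombination is the target 7; no ring arises at any stage.
Enabling feature: C2–C23 is an unbranched CH2 chain with no ring, stereocentre or heteroatom, and C4 and C5 are plain CH2 groups. Both radicals are therefore primary and unstabilised and couple rather than oxidise further, with the C1 ester three carbons away.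
No organozinc, alkyl halide, palladium or phosphine is used, so zinc insertion next to an ester and β-hydride elimination cannot occur.

Key step: step 2

Remark: the target is achiral and acyclic (the benzyl ester of unbranched C23 tricosanoic acid), so no stereocentre has to be set and no ring closed.

Step 1
Reactants: 1 glutaric anhydride; 2 benzyl alcohol
Product: 3 5-(benzyloxy)-5-oxopentanoic acid (monobenzyl glutarate)
Conditions: 1 (1.0 equiv), 2 (1.05 equiv), DMAP (5 mol%), toluene, 80 °C, 6 h; acid–base extractive work-up
Reagents that add atoms: none
Why: DMAP-catalysed alcoholysis of a cyclic anhydride joins one alcohol to one anhydride, so the half ester should form without the mono/di-ester mixture of a statistical esterification, and the slight excess of 2 stays in the organic wash.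

Step 2
Reactants: 3 5-(benzyloxy)-5-oxopentanoic acid; 4 icosanoic acid (arachidic acid)
Product: 7 benzyl tricosanoate, via nonadecyl radical 5 (not isolated), via 4-benzyloxy-4-oxobutyl radical 6 (not isolated)
Conditions: 4 (1.0 equiv), 3 (4.0 equiv), NaOMe (0.25 equiv, about 5% neutralisation of total acid), MeOH, 50 °C, undivided cell, smooth Pt anode and Pt cathode, 0.2 A cm−2, about 1.3 F per mol of acid, polarity switched every 30 s, current stopped while the solution is still acidic
Reagents that add atoms: none
Why: Each carboxylate is oxidised by one electron at the platinum anode and the acyloxy radicals lose CO2; the nonadecyl radical 5 from 4 and the ester radical 6 from 3 then recombine in the anode layer to form the C4–C5 bond, while the carboxyl protons are reduced to H2 at the cathode. The closest known reaction type is the mixed (crossed) Kolbe electrolysis of a fatty acid with an alkyl hydrogen ester of a dicarboxylic acid, the classical chain extension of fatty acids. No ring is closed and no stereocentre is formed. The selectivity needed is cross- over homo-coupling; it is statistical, so the fourfold excess of the cheap half ester 3 should steer most nonadecyl radicals to an ester radical, and the symmetrical by-products (a C38 alkane and a dibenzyl C8 diester) carry one ester fewer or one more than 7 and should separate on silica or by crystallisation. Both radicals are primary and unstabilised, so further oxidation to cations (the Hofer–Moest path) should stay minor at high current density on smooth platinum in weakly acidic methanol. The benzyl ester should survive because the carboxylate layer on the anode shields the arene, the Z geometry of the ester holds the benzylic hydrogens away from the radical centre of 6, and the current is stopped before the medium turns alkaline, so methoxide cannot exchange the ester.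

**Compound list**
1 | glutaric anhydride (oxane-2,6-dione) | O=C1CCCC(=O)O1 | starting material
2 | benzyl alcohol | OCc1ccccc1 | starting material
3 | 5-(benzyloxy)-5-oxopentanoic acid (monobenzyl glutarate) | OC(=O)CCCC(=O)OCc1ccccc1 | intermediate
4 | icosanoic acid (arachidic acid) | CCCCCCCCCCCCCCCCCCCC(=O)O | starting material
5 | nonadecyl radical | [CH2]CCCCCCCCCCCCCCCCCC | intermediate
6 | 4-benzyloxy-4-oxobutyl radical | [CH2]CCC(=O)OCc1ccccc1 | intermediate
7 | benzyl tricosanoate | CCCCCCCCCCCCCCCCCCCCCCC(=O)OCc1ccccc1 | target

Total step count: 2
Longest linear sequence: 2 steps (1 → 3 → 7; 4 enters in the last step)

**Steps most likely to fail** (the route has only two steps, so both are given, the riskier first)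

Step 2. What may go wrong:
- homo-coupling of each radical with itself would consume the acids;
- a waxy film could passivate the anode;
- the radicals could be oxidised by a second electron to cations that are trapped by methanol;
- the benzyl ester could undergo methanolysis if the electrolysis is carried past the acidic stage.

Fallback, which gives up the radical coupling for an olefin cross-metathesis followed by a chemoselective reduction: setting out from benzyl alcohol 2, acid-catalysed esterification with undec-10-enoic acid (TsOH cat., toluene, Dean–Stark) would give benzyl undec-10-enoate F1. Cross-metathesis of F1 with tetradec-1-ene (4 equiv; second-generation Grubbs catalyst (H2IMes)(PCy3)Cl2Ru=CHPh, 2 mol%; 1,4-benzoquinone 10 mol% against double-bond migration; CH2Cl2, 40 °C) would give benzyl (E)-tricos-10-enoate F2 together with some Z isomer. Diimide reduction (2-nitrobenzenesulfonohydrazide, Et3N, CH2Cl2, room temperature) should saturate the C10–C11 double bond of both isomers without hydrogenolysis of the benzyl ester, and would come back to the route at 7.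

Step 1. What may go wrong:
- adventitious water could hydrolyse the anhydride;
- the half ester could disproportionate to diester and diacid on prolonged heating, leaving glutaric acid that would cross-link in the electrolysis.

Fallback, which replaces the ring opening by exhaustive esterification and selective monohydrolysis: setting out from glutaric anhydride 1 and benzyl alcohol 2 (2.5 equiv), TsOH-catalysed esterification with azeotropic removal of water would give dibenzyl glutarate F3. Monosaponification of F3 (KOH 1.0 equiv, THF/H2O, 0 °C), extraction of the acid into aqueous base and acidification would come back to the route at 3.

**Further compounds**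
F1 | step 2 | benzyl undec-10-enoate | C=CCCCCCCCCC(=O)OCc1ccccc1
F2 | step 2 | benzyl (E)-tricos-10-enoate | CCCCCCCCCCCC/C=C/CCCCCCCCC(=O)OCc1ccccc1
F3 | step 1 | dibenzyl glutarate (dibenzyl pentanedioate) | O=C(CCCC(=O)OCc1ccccc1)OCc1ccccc1
A1 | direct plan | benzyl 3-bromopropanoate | BrCCC(=O)OCc1ccccc1
A2 | direct plan | (3-benzyloxy-3-oxopropyl)zinc bromide | Br[Zn]CCC(=O)OCc1ccccc1
A3 | direct plan | 1-bromoicosane | CCCCCCCCCCCCCCCCCCCCBr
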